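**Retrosynthetic overview**

1. Target ⇐ buffered fluoride desilylation of the tris-silylated (S)-2H-chromene ⇐ mesylation/β-elimination of a (2S,4S)-chroman-4-ol, in which C4 is only a temporary stereocentre.
2. (2S,4S)-Chromanol ⇐ Noyori transfer hydrogenation of the racemic chroman-4-one (the catalyst sets 4S in both enantiomers), then chromatographic removal of the (2R,4S)-diastereomer, which fixes C2 as S.
3. Chroman-4-one ⇐ key disconnection C2–C3, then O1–C2: Kabbe intermolecular crossed aldol condensation with oxa-Michael closure between a 5-(2-arylethyl)-2-hydroxyacetophenone and (E)-7-silyloxy-6-methylhept-5-en-2-one.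
4. Acetophenone fragment ⇐ Heck coupling and hydrogenation (5-bromo-2-hydroxyacetophenone + MOM-protected 2,3-dihydroxystyrene); ketone fragment ⇐ E-selective SeO2 allylic oxidation of 6-methylhept-5-en-2-one.
5. Ring order: both benzene rings are bought; the pyran ring is the only ring built, first as the chromanone in the aldol step and dehydrated to the 2H-chromene near the end.

Assumption: the SMILES is read as the (2S)-chromene with an (E)-allylic alcohol; the aldol ring construction gives C2 as a racemate, so single-enantiomer material comes from catalyst-controlled reduction plus diastereomer separation (about 98% ee expected, at most 50% yield in that step).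

**Route**

Step 1
Reactants: 1 2,3-dihydroxybenzaldehyde
Product: 2 2,3-bis(methoxymethoxy)benzaldehyde
Conditions: MOMCl (3 equiv), i-Pr2NEt (4 equiv), CH2Cl2, 0 °C → 40 °C
Reagents that add atoms: chloromethyl methyl ether (MOMCl), COCCl
Why: Base-mediated O-alkylation (MOM acetal protection) masks both phenols in a form that is stable to the ylide, the Heck base, hydrogenation and the amine of the aldol step; no stereocentre is formed.

Step 2
Reactants: 2 2,3-bis(methoxymethoxy)benzaldehyde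
Product: 3 1-ethenyl-2,3-bis(methoxymethoxy)benzene
Conditions: Ph3PCH3Br, KOt-Bu, THF, 0 °C → rt
Reagents that add atoms: methyltriphenylphosphonium bromide, C[P+](c1ccccc1)(c1ccccc1)c1ccccc1.[Br-]
Why: Wittig methylenation of the aryl aldehyde with the non-stabilised ylide gives the styrene, and the MOM acetals are inert to the basic ylide.

Step 3
Reactants: 3 1-ethenyl-2,3-bis(methoxymethoxy)benzene; 4 1-(5-bromo-2-hydroxyphenyl)ethan-1-one
Product: 5 1-[5-[(E)-2-[2,3-bis(methoxymethoxy)phenyl]ethenyl]-2-hydroxyphenyl]ethan-1-one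
Conditions: Pd(OAc)2 (5 mol %), P(o-tol)3 (12 mol %), Et3N, DMF, 100 °C
Reagents that add atoms: none
Why: Mizoroki–Heck coupling, in which the aryl bromide adds oxidatively to zerovalent palladium formed in the flask, the styrene inserts at its terminal carbon and syn-β-hydride elimination gives the (E)-stilbene, with the chelated phenol and the ketone tolerated.

Step 4
Reactants: 5 1-[5-[(E)-2-[2,3-bis(methoxymethoxy)phenyl]ethenyl]-2-hydroxyphenyl]ethan-1-one
Product: 6 1-[5-[2-[2,3-bis(methoxymethoxy)phenyl]ethyl]-2-hydroxyphenyl]ethan-1-one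
Conditions: H2 (1 atm), 10% Pd/C, EtOAc, rt
Reagents that add atoms: none
Why: Heterogeneous catalytic hydrogenation saturates the stilbene double bond under neutral conditions that leave the MOM acetals, the hydrogen-bonded aryl ketone and the phenol untouched.

Step 5
Reactants: 7 6-methylhept-5-en-2-one
Product: 8 (5E)-7-hydroxy-6-methylhept-5-en-2-one
Conditions: SeO2 (0.5 equiv), t-BuOOH (2 equiv), salicylic acid (10 mol %), CH2Cl2, 0 °C → rt
Reagents that add atoms: tert-butyl hydroperoxide, CC(C)(C)OO (terminal source of the new oxygen); selenium dioxide SeO2, O=[Se]=O (relays the oxygen)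
Why: SeO2/t-BuOOH allylic oxidation proceeds by an ene reaction and [2,3]-sigmatropic shift that hydroxylates the methyl group trans to the chain, which fixes the (E)-allylic alcohol geometry.

Step 6
Reactants: 8 (5E)-7-hydroxy-6-methylhept-5-en-2-one
Product: 9 (5E)-7-[tert-butyl(diphenyl)silyl]oxy-6-methylhept-5-en-2-one
Conditions: TBDPSCl, imidazole, CH2Cl2, 0 °C → rt
Reagents that add atoms: tert-butyl(chloro)diphenylsilane (TBDPSCl), CC(C)(C)[Si](Cl)(c1ccccc1)c1ccccc1
Why: Imidazole-promoted silylation of the primary alcohol installs a TBDPS ether that withstands pyrrolidine, dilute methanolic HCl and the reduction, and falls with fluoride at the end.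

Step 7
Reactants: 6 1-[5-[2-[2,3-bis(methoxymethoxy)phenyl]ethyl]-2-hydroxyphenyl]ethan-1-one; 9 (5E)-7-[tert-butyl(diphenyl)silyl]oxy-6-methylhept-5-en-2-one
Product: 11 rac-6-[2-[2,3-bis(methoxymethoxy)phenyl]ethyl]-2-[(3E)-5-[tert-butyl(diphenyl)silyl]oxy-4-methylpent-3-en-1-yl]-2-methyl-2,3-dihydro-4H-chromen-4-one, via aldol-condensation enone 10 (not isolated)
Conditions: pyrrolidine (0.5 equiv), 9 (1.5 equiv), EtOH, reflux
Reagents that add atoms: none
Why: Kabbe reaction, a pyrrolidine-mediated intermolecular crossed aldol condensation of the acetophenone methyl group (future C3) with the ketone carbonyl (future C2) that gives enone 10, whose phenol closes the pyranone ring by 6-endo oxa-Michael addition; C2 is formed as a racemate and is resolved in step 10.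

Step 8
Reactants: 11 rac-bis-MOM chroman-4-one
Product: 12 rac-2-[(3E)-5-[tert-butyl(diphenyl)silyl]oxy-4-methylpent-3-en-1-yl]-6-[2-(2,3-dihydroxyphenyl)ethyl]-2-methyl-2,3-dihydro-4H-chromen-4-one
Conditions: HCl (1.25 M in MeOH), THF, rt
Reagents that add atoms: none
Why: Acid-catalysed acetal methanolysis removes the two aryl MOM groups at the robust ketone stage, while the primary TBDPS ether and the trisubstituted alkene tolerate dilute methanolic HCl.

Step 9
Reactants: 12 rac-catechol chroman-4-one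
Product: 13 rac-6-[2-[2,3-bis[tert-butyl(dimethyl)silyl]oxyphenyl]ethyl]-2-[(3E)-5-[tert-butyl(diphenyl)silyl]oxy-4-methylpent-3-en-1-yl]-2-methyl-2,3-dihydro-4H-chromen-4-one
Conditions: TBSCl (3 equiv), imidazole (6 equiv), DMF, rt
Reagents that add atoms: tert-butyl(chloro)dimethylsilane (TBSCl), CC(C)(C)[Si](C)(C)Cl
Why: Imidazole-promoted silylation converts the catechol into its bis-TBS ether so that the final unmasking uses buffered fluoride instead of acid on the chromene.

Step 10
Reactants: 13 rac-tris-silyl chroman-4-one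
Product: 14 (2S,4S)-6-[2-[2,3-bis[tert-butyl(dimethyl)silyl]oxyphenyl]ethyl]-2-[(3E)-5-[tert-butyl(diphenyl)silyl]oxy-4-methylpent-3-en-1-yl]-2-methyl-3,4-dihydro-2H-chromen-4-ol
Conditions: RuCl[(S,S)-TsDPEN](p-cymene) (2 mol %), HCO2H/Et3N (5:2), CH2Cl2, 30 °C; then SiO2 chromatography (the (2R,4S)-diastereomer is removed)
Reagents that add atoms: none
Why: Noyori–Ikariya asymmetric transfer hydrogenation delivers hydride to the same face of the aryl ketone in both enantiomers of 13 and sets C4 as S, so the (2S)-ketone gives 14 (2S,4S; 4-OH cis to 2-CH3, confirmed by NOE) and the (2R)-ketone gives the separable (2R,4S)-diastereomer, and isolating 14 fixes C2 as S.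

Step 11
Reactants: 14 (2S,4S)-tris-silyl chroman-4-ol
Product: 16 (2S)-6-[2-[2,3-bis[tert-butyl(dimethyl)silyl]oxyphenyl]ethyl]-2-[(3E)-5-[tert-butyl(diphenyl)silyl]oxy-4-methylpent-3-en-1-yl]-2-methyl-2H-chromene, via benzylic mesylate 15 (not isolated)
Conditions: MsCl, Et3N, CH2Cl2, 0 °C; then DBU, 0 °C → rt, dark
Reagents that add atoms: none
Why: Mesylation of the benzylic alcohol and base-induced β-elimination toward C3 form the chromene double bond without acid, which erases C4 and leaves the quaternary C2–O bond and its (S)-configuration untouched.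

Step 12
Reactants: 16 (2S)-tris-silyl 2H-chromene
Product: 17 3-[2-[(2S)-2-[(3E)-5-hydroxy-4-methylpent-3-en-1-yl]-2-methyl-2H-chromen-6-yl]ethyl]benzene-1,2-diol (CNP0267525.1)
Conditions: Bu4NF (4 equiv), AcOH (4 equiv), THF, 0 °C → rt, argon, dark
Reagents that add atoms: none
Why: Fluoride-mediated desilylation cleaves the two aryl TBS ethers and the primary TBDPS ether under acetic-acid-buffered, oxygen-free conditions that preserve the catechol, the light-sensitive chromene and the C2 stereocentre.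

**Compound list**

1 | 2,3-dihydroxybenzaldehyde | O=Cc1cccc(O)c1O | starting material
2 | 2,3-bis(methoxymethoxy)benzaldehyde | O=Cc1cccc(OCOC)c1OCOC | intermediate
3 | 1-ethenyl-2,3-bis(methoxymethoxy)benzene | C=Cc1cccc(OCOC)c1OCOC | intermediate
4 | 1-(5-bromo-2-hydroxyphenyl)ethan-1-one | CC(=O)c1cc(Br)ccc1O | starting material
5 | 1-[5-[(E)-2-[2,3-bis(methoxymethoxy)phenyl]ethenyl]-2-hydroxyphenyl]ethan-1-one | CC(=O)c1cc(/C=C/c2cccc(OCOC)c2OCOC)ccc1O | intermediate
6 | 1-[5-[2-[2,3-bis(methoxymethoxy)phenyl]ethyl]-2-hydroxyphenyl]ethan-1-one | CC(=O)c1cc(CCc2cccc(OCOC)c2OCOC)ccc1O | intermediate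
7 | 6-methylhept-5-en-2-one | CC(=O)CCC=C(C)C | starting material
8 | (5E)-7-hydroxy-6-methylhept-5-en-2-one | CC(=O)CC/C=C(\C)CO | intermediate
9 | (5E)-7-[tert-butyl(diphenyl)silyl]oxy-6-methylhept-5-en-2-one | CC(=O)CC/C=C(\C)CO[Si](c1ccccc1)(c1ccccc1)C(C)(C)C | intermediate
10 | (6E)-1-[5-[2-[2,3-bis(methoxymethoxy)phenyl]ethyl]-2-hydroxyphenyl]-8-[tert-butyl(diphenyl)silyl]oxy-3,7-dimethylocta-2,6-dien-1-one (C2=C3 as E/Z mixture; not isolated) | CC(=CC(=O)c1cc(CCc2cccc(OCOC)c2OCOC)ccc1O)CC/C=C(\C)CO[Si](c1ccccc1)(c1ccccc1)C(C)(C)C | intermediate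
11 | rac-6-[2-[2,3-bis(methoxymethoxy)phenyl]ethyl]-2-[(3E)-5-[tert-butyl(diphenyl)silyl]oxy-4-methylpent-3-en-1-yl]-2-methyl-2,3-dihydro-4H-chromen-4-one (racemic at C2) | C/C(=C\CCC1(C)CC(=O)c2cc(CCc3cccc(OCOC)c3OCOC)ccc2O1)CO[Si](c1ccccc1)(c1ccccc1)C(C)(C)C | intermediate
12 | rac-2-[(3E)-5-[tert-butyl(diphenyl)silyl]oxy-4-methylpent-3-en-1-yl]-6-[2-(2,3-dihydroxyphenyl)ethyl]-2-methyl-2,3-dihydro-4H-chromen-4-one (racemic at C2) | C/C(=C\CCC1(C)CC(=O)c2cc(CCc3cccc(O)c3O)ccc2O1)CO[Si](c1ccccc1)(c1ccccc1)C(C)(C)C | intermediate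
13 | rac-6-[2-[2,3-bis[tert-butyl(dimethyl)silyl]oxyphenyl]ethyl]-2-[(3E)-5-[tert-butyl(diphenyl)silyl]oxy-4-methylpent-3-en-1-yl]-2-methyl-2,3-dihydro-4H-chromen-4-one (racemic at C2) | C/C(=C\CCC1(C)CC(=O)c2cc(CCc3cccc(O[Si](C)(C)C(C)(C)C)c3O[Si](C)(C)C(C)(C)C)ccc2O1)CO[Si](c1ccccc1)(c1ccccc1)C(C)(C)C | intermediate
14 | (2S,4S)-6-[2-[2,3-bis[tert-butyl(dimethyl)silyl]oxyphenyl]ethyl]-2-[(3E)-5-[tert-butyl(diphenyl)silyl]oxy-4-methylpent-3-en-1-yl]-2-methyl-3,4-dihydro-2H-chromen-4-ol | C/C(=C\CC[C@@]1(C)C[C@H](O)c2cc(CCc3cccc(O[Si](C)(C)C(C)(C)C)c3O[Si](C)(C)C(C)(C)C)ccc2O1)CO[Si](c1ccccc1)(c1ccccc1)C(C)(C)C | intermediate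
15 | (2S,4S)-6-[2-[2,3-bis[tert-butyl(dimethyl)silyl]oxyphenyl]ethyl]-2-[(3E)-5-[tert-butyl(diphenyl)silyl]oxy-4-methylpent-3-en-1-yl]-2-methyl-3,4-dihydro-2H-chromen-4-yl methanesulfonate (not isolated) | C/C(=C\CC[C@@]1(C)C[C@H](OS(C)(=O)=O)c2cc(CCc3cccc(O[Si](C)(C)C(C)(C)C)c3O[Si](C)(C)C(C)(C)C)ccc2O1)CO[Si](c1ccccc1)(c1ccccc1)C(C)(C)C | intermediate
16 | (2S)-6-[2-[2,3-bis[tert-butyl(dimethyl)silyl]oxyphenyl]ethyl]-2-[(3E)-5-[tert-butyl(diphenyl)silyl]oxy-4-methylpent-3-en-1-yl]-2-methyl-2H-chromene | C/C(=C\CC[C@@]1(C)C=Cc2cc(CCc3cccc(O[Si](C)(C)C(C)(C)C)c3O[Si](C)(C)C(C)(C)C)ccc2O1)CO[Si](c1ccccc1)(c1ccccc1)C(C)(C)C | intermediate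
17 | 3-[2-[(2S)-2-[(3E)-5-hydroxy-4-methylpent-3-en-1-yl]-2-methyl-2H-chromen-6-yl]ethyl]benzene-1,2-diol | C/C(=C\CC[C@@]1(C)C=Cc2cc(CCc3cccc(O)c3O)ccc2O1)CO | target

**Totals**

Total step count: 12. Longest linear sequence: 10 steps (1 → 2 → 3 → 5 → 6 → 11 → 12 → 13 → 14 → 16 → 17; steps 1–4 and 7–12).

**Steps most likely to fail and their fallbacks**

Step 10 (resolution). Compound 14 and its (2R,4S)-diastereomer may co-elute, or the catalyst may not fully override the C2 centre. The fallback sets out from 13 and comes back at 16. Racemic 13 is separated by preparative chromatography on a chiral stationary phase (amylose tris(3,5-dimethylphenylcarbamate), CO2/i-PrOH) into the (2S)-ketone F1 and the (2R)-ketone F2. F1 is identified by converting a sample to 14. It is reduced with NaBH4 (MeOH/THF, 0 °C) to the C4-epimeric (2S)-chromanols F3. These are converted with MsCl/Et3N into the epimeric mesylates F4 and eliminated with DBU as in the main route. Both C4 epimers converge on 16 because C4 becomes sp2.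

Step 7 (Kabbe condensation). Self-condensation of 9 or incomplete ring closure may keep the yield low. The fallback sets out from 6 and 9 and comes back at 12. Compound 6 is converted into its dianion with LiN(i-Pr)2 (2.2 equiv, THF, −78 °C) and added to 9 in a directed lithium-enolate aldol addition, giving the tertiary aldol F5. Methanolic HCl (50 °C) then dehydrates F5, closes the pyranone ring through the phenol and removes both MOM groups in the same operation, delivering 12 directly.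

Step 5 (SeO2 oxidation). Over-oxidation to the enal and a modest yield are typical. The fallback sets out from 7 and comes back at 9. Compound 7 is ozonolysed (O3, CH2Cl2, −78 °C; Me2S) to 4-oxopentanal F6. F6 reacts at the aldehyde only with ethyl 2-(triphenylphosphoranylidene)propanoate (CH2Cl2, rt) to give ethyl (2E)-2-methyl-6-oxohept-2-enoate F7, with the E geometry set by the stabilised ylide. Excess i-Bu2AlH (CH2Cl2, −78 °C) reduces ester and ketone to (2E)-2-methylhept-2-ene-1,6-diol F8. Selective silylation of the primary allylic hydroxyl (TBDPSCl 1.05 equiv, imidazole, 0 °C) gives (5E)-7-[tert-butyl(diphenyl)silyl]oxy-6-methylhept-5-en-2-ol F9. Dess–Martin oxidation of the secondary alcohol returns ketone 9.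

**Further compounds**

F1 | step 10 | (2S)-enantiomer of 13 | C/C(=C\CC[C@@]1(C)CC(=O)c2cc(CCc3cccc(O[Si](C)(C)C(C)(C)C)c3O[Si](C)(C)C(C)(C)C)ccc2O1)CO[Si](c1ccccc1)(c1ccccc1)C(C)(C)C
F2 | step 10 | (2R)-enantiomer of 13 | C/C(=C\CC[C@]1(C)CC(=O)c2cc(CCc3cccc(O[Si](C)(C)C(C)(C)C)c3O[Si](C)(C)C(C)(C)C)ccc2O1)CO[Si](c1ccccc1)(c1ccccc1)C(C)(C)C
F3 | step 10 | (2S)-chroman-4-ol corresponding to 14 as a mixture of C4 epimers | C/C(=C\CC[C@@]1(C)CC(O)c2cc(CCc3cccc(O[Si](C)(C)C(C)(C)C)c3O[Si](C)(C)C(C)(C)C)ccc2O1)CO[Si](c1ccccc1)(c1ccccc1)C(C)(C)C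
F4 | step 10 | (2S)-chroman-4-yl methanesulfonate corresponding to 15 as a mixture of C4 epimers | C/C(=C\CC[C@@]1(C)CC(OS(C)(=O)=O)c2cc(CCc3cccc(O[Si](C)(C)C(C)(C)C)c3O[Si](C)(C)C(C)(C)C)ccc2O1)CO[Si](c1ccccc1)(c1ccccc1)C(C)(C)C
F5 | step 7 | rac-(6E)-1-[5-[2-[2,3-bis(methoxymethoxy)phenyl]ethyl]-2-hydroxyphenyl]-8-[tert-butyl(diphenyl)silyl]oxy-3-hydroxy-3,7-dimethyloct-6-en-1-one | CC(O)(CC(=O)c1cc(CCc2cccc(OCOC)c2OCOC)ccc1O)CC/C=C(\C)CO[Si](c1ccccc1)(c1ccccc1)C(C)(C)C
F6 | step 5 | 4-oxopentanal | CC(=O)CCC=O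
F7 | step 5 | ethyl (2E)-2-methyl-6-oxohept-2-enoate | CCOC(=O)/C(C)=C/CCC(C)=O
F8 | step 5 | (2E)-2-methylhept-2-ene-1,6-diol (racemic) | CC(O)CC/C=C(\C)CO
F9 | step 5 | (5E)-7-[tert-butyl(diphenyl)silyl]oxy-6-methylhept-5-en-2-ol (racemic) | CC(O)CC/C=C(\C)CO[Si](c1ccccc1)(c1ccccc1)C(C)(C)C
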